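Numbering: half A is the 4,5-dimethoxy-7-methylnaphthalen-2-ol unit (bonded through A-C1), half B the 5-methoxy-2-methylnaphthalene-4,6-diol unit (bonded through B-C1).
Retrosynthesis: the lone CH B-C3, between methyl-bearing B-C2 and hydroxyl-bearing B-C4 in the oxygenated ring of half B, is excised (B-C2–B-C3 and B-C3–B-C4 cut). This 2-unsubstituted 1-naphthol array is what one-carbon insertion into the enol ether of a 2-methyl-3-arylindan-1-one delivers.
The indanone is cut at B-C1–B-C8a (Nazarov) and B-C1=B-C2 (aldol) into an A-C1 naphthaldehyde and an aryl ethyl ketone; half A is cut at A-C3–A-C4 (Claisen), A-C1–A-C2 (toluate acylation) and A-C4–A-C4a (carboxylation).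
Forward: second ring of half A by Claisen closure, formylation at A-C1, aldol union with the ketone, five-membered ring by Nazarov closure, expansion to the six-membered B-C1 to B-C4 ring by dibromocarbene, then hydrodebromination and removal of two isopropyl ethers.
Stereochemistry: the target has no stereocentre and the biaryl axis is left uncontrolled; the indanone stereocentres are racemic and are erased by enol ether formation and aromatisation.

Key step: step 14

Assumption: the target is drawn without an axial descriptor, so the biaryl is prepared as the racemate with no control of the axis.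

Step 1
Reactants: 1 3,5-dimethylanisole
Product: 3 methyl 2-methoxy-4,6-dimethylbenzoate, via aryllithium 2 (not isolated)
Conditions: n-BuLi, TMEDA, Et2O, 0 °C to rt; then added to excess ClCO2Me, −78 °C
Reagents that add atoms: methyl chloroformate COC(=O)Cl
Why: Directed ortho-metalation places lithium next to the methoxy group (both such positions are equivalent), and inverse quench of the hindered aryllithium with excess chloroformate should stop at the ester.

Step 2
Reactants: 3 methyl 2-methoxy-4,6-dimethylbenzoate; 4 N-methoxy-N-methylacetamide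
Product: 6 methyl 2-methoxy-4-methyl-6-(2-oxopropyl)benzoate, via benzylic lithium species 5 (not isolated)
Conditions: LiN(i-Pr)2 (1.2 equiv), THF, −78 °C; then 4, −78 °C; dilute aq. HCl
Reagents that add atoms: none
Why: Lateral lithiation of an ortho-toluate (ester coordination makes the ortho methyl the acidic one) followed by acylation with a Weinreb amide, whose chelated tetrahedral adduct prevents over-addition and protects the new ketone until work-up.

Step 3
Reactants: 6 methyl 2-methoxy-4-methyl-6-(2-oxopropyl)benzoate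
Product: 7 8-methoxy-6-methylnaphthalene-1,3-diol
Conditions: KOt-Bu (2.2 equiv), THF, 0 °C to rt, argon; then aq. HCl
Reagents that add atoms: none
Why: Intramolecular Claisen (Dieckmann-type, 6-exo-trig) condensation of the methyl-ketone enolate onto the aryl ester gives a cyclic 1,3-diketone that aromatises irreversibly to the naphthalene-1,3-diol.

Step 4
Reactants: 7 8-methoxy-6-methylnaphthalene-1,3-diol
Product: 8 8-methoxy-6-methyl-3-(propan-2-yloxy)naphthalen-1-ol
Conditions: dry HCl, i-PrOH, 50 °C
Reagents that add atoms: propan-2-ol CC(C)O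
Why: Acid-catalysed mono-etherification of a naphthalene-1,3-diol runs through the C4-protonated keto tautomer (a vinylogous acid) and exchanges only the non-benzylic 3-oxygen, as in the known preparation of 3-alkoxy-1-naphthols; the peri-hindered 1-hydroxyl stays free.

Step 5
Reactants: 8 8-methoxy-6-methyl-3-(propan-2-yloxy)naphthalen-1-ol
Product: 9 1,8-dimethoxy-6-methyl-3-(propan-2-yloxy)naphthalene (half A numbering: 4,5-dimethoxy-7-methyl-2-isopropoxynaphthalene)
Conditions: MeI, K2CO3, DMF, rt to 40 °C
Reagents that add atoms: iodomethane CI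
Why: Williamson O-methylation of the remaining peri-hydroxyl; the isopropyl ether is inert to these conditions.

Step 6
Reactants: 9 1,8-dimethoxy-6-methyl-3-(propan-2-yloxy)naphthalene
Product: 11 4,5-dimethoxy-7-methyl-2-(propan-2-yloxy)naphthalene-1-carbaldehyde, via iminium salt 10 (not isolated)
Conditions: POCl3, DMF, 0 to 60 °C; then aq. NaOAc
Reagents that add atoms: N,N-dimethylformamide CN(C)C=O
Why: Vilsmeier–Haack formylation should occur at A-C1, the alpha position ortho to the isopropoxy group and para to the A-C4 methoxy group, in line with the C4 formylation of 1,3-dialkoxynaphthalenes.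

Step 7
Reactants: 12 2,3-dihydroxybenzaldehyde
Product: 13 2-hydroxy-3-(propan-2-yloxy)benzaldehyde
Conditions: NaH (2.2 equiv), DMSO, rt; then 2-bromopropane (1.05 equiv); aq. HCl
Reagents that add atoms: 2-bromopropane CC(C)Br
Why: Williamson alkylation of the dianion is regioselective, because the 3-oxide, neither conjugated with nor chelated to the formyl group, is the more nucleophilic oxygen.

Step 8
Reactants: 13 2-hydroxy-3-(propan-2-yloxy)benzaldehyde
Product: 14 2-methoxy-3-(propan-2-yloxy)benzaldehyde
Conditions: MeI, K2CO3, DMF, rt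
Reagents that add atoms: iodomethane CI
Why: Williamson O-methylation of the remaining, formyl-chelated phenol.

Step 9
Reactants: 14 2-methoxy-3-(propan-2-yloxy)benzaldehyde
Product: 15 1-[2-methoxy-3-(propan-2-yloxy)phenyl]propan-1-ol (racemic)
Conditions: EtMgBr, THF, 0 °C; then water
Reagents that add atoms: ethylmagnesium bromide CC[Mg]Br
Why: Grignard addition to the aldehyde gives the racemic benzylic alcohol, whose stereocentre is removed in the next step.

Step 10
Reactants: 15 1-[2-methoxy-3-(propan-2-yloxy)phenyl]propan-1-ol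
Product: 16 1-[2-methoxy-3-(propan-2-yloxy)phenyl]propan-1-one
Conditions: Dess–Martin periodinane, CH2Cl2, rt
Reagents that add atoms: none
Why: Dess–Martin oxidation converts the secondary benzylic alcohol into the aryl ethyl ketone under neutral conditions that leave both ethers untouched.

Step 11
Reactants: 16 1-[2-methoxy-3-(propan-2-yloxy)phenyl]propan-1-one; 11 4,5-dimethoxy-7-methyl-2-(propan-2-yloxy)naphthalene-1-carbaldehyde
Product: 19 (E)-3-[4,5-dimethoxy-7-methyl-2-(propan-2-yloxy)naphthalen-1-yl]-1-[2-methoxy-3-(propan-2-yloxy)phenyl]-2-methylprop-2-en-1-one, via lithium aldolate 17 (not isolated), via mesylate 18 (not isolated)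
Conditions: LiN(SiMe3)2 (1.05 equiv), THF, −78 °C; then 11, −78 to −40 °C; then MsCl, to 0 °C; then DBU, rt
Reagents that add atoms: none
Why: Directed aldol addition of the lithium enolate to the non-enolisable, hindered aldehyde is made irreversible by mesylation, and base-induced elimination (aldol condensation), eased by the donor-rich naphthyl group, should give the conjugated (E)-enone as the thermodynamic isomer.

Step 12
Reactants: 19 (E)-enone
Product: 20 3-[4,5-dimethoxy-7-methyl-2-(propan-2-yloxy)naphthalen-1-yl]-7-methoxy-2-methyl-6-(propan-2-yloxy)-2,3-dihydro-1H-inden-1-one (racemic, cis/trans mixture)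
Conditions: CF3CO2H, ClCH2CH2Cl, 60 °C
Reagents that add atoms: none
Why: Nazarov cyclisation of an aryl vinyl ketone: the O-protonated enone closes by conrotatory 4π electrocyclisation onto the only free ortho carbon of the benzoyl ring, which is para to the isopropoxy group, and rearomatisation and ketonisation give the indanone, whose two racemic stereocentres are both erased later.

Step 13
Reactants: 20 indanone
Product: 21 tert-butyl({1-[4,5-dimethoxy-7-methyl-2-(propan-2-yloxy)naphthalen-1-yl]-4-methoxy-2-methyl-5-(propan-2-yloxy)-1H-inden-3-yl}oxy)dimethylsilane (racemic)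
Conditions: TBSOTf, Et3N, CH2Cl2, 0 °C to rt
Reagents that add atoms: tert-butyldimethylsilyl trifluoromethanesulfonate CC(C)(C)[Si](C)(C)OS(=O)(=O)C(F)(F)F
Why: Soft enolisation with a silyl triflate and an amine can enolise only toward C2, giving the tetrasubstituted silyl enol ether, and the weak base avoids deprotonating the doubly benzylic C3–H.

Step 14
Reactants: 21 silyl enol ether; 22 bromoform
Product: 25 2-bromo-4-[4,5-dimethoxy-7-methyl-2-(propan-2-yloxy)naphthalen-1-yl]-8-methoxy-3-methyl-7-(propan-2-yloxy)naphthalen-1-ol, via dibromocyclopropane 23 (not isolated), via bromo enone 24 (not isolated)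
Conditions: CHBr3 (2 equiv), KOt-Bu added in portions, hexane, −20 to 20 °C; then Bu4NF, THF, 0 °C
Reagents that add atoms: none
Why: KOt-Bu deprotonates bromoform and alpha-elimination gives dibromocarbene, which cyclopropanates the electron-rich tetrasubstituted enol ether bond of 21 from the face away from the naphthyl group to give 23. The strained siloxy dibromocyclopropane then ionises with loss of the endo bromide and disrotatory two-electron electrocyclic opening of the ring-fusion bond, so the carbene carbon becomes B-C3, bonded to B-C2 and B-C4, and the five-membered ring becomes the six-membered B-C1 to B-C4 ring; the ring therefore arises by ring expansion through cleavage of the zero-atom bridge, not by an exo or endo cyclisation. Loss of the silyl group gives bromo enone 24, which aromatises by enolisation through the doubly benzylic B-C1–H, and the fluoride treatment frees any naphthol that has been re-silylated. The closest known reaction type is the dihalocarbene one-carbon ring expansion of cyclic silyl enol ethers and of indenes to 2-halo-1-naphthols and 2-halonaphthalenes. No stereocentre is created and the only one in 21 is destroyed. Chemoselectivity for the enol ether over the alkoxynaphthalene rests on its much higher nucleophilicity, keeping bromoform in excess over slowly added base at low temperature suppresses base-induced migration of the indene double bond, and the insertion site is fixed because only the ring-fusion bond can open.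

Step 15
Reactants: 25 bromonaphthol
Product: 26 4-[4,5-dimethoxy-7-methyl-2-(propan-2-yloxy)naphthalen-1-yl]-8-methoxy-3-methyl-7-(propan-2-yloxy)naphthalen-1-ol
Conditions: H2 (1 atm), Pd/C, Et3N, EtOAc/MeOH, rt
Reagents that add atoms: none
Why: Catalytic hydrodehalogenation of the aryl bromide over Pd/C with an amine as HBr scavenger; aryl ethers, the free naphthol and the naphthalene rings are inert at 1 atm and room temperature.

Step 16
Reactants: 26 bis(isopropyl ether)
Product: 27 4,5,5'-trimethoxy-2',7-dimethyl-[1,1'-binaphthalene]-2,4',6'-triol (target)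
Conditions: BCl3, CH2Cl2, −78 to 0 °C, argon; then MeOH/water
Reagents that add atoms: none
Why: BCl3-mediated ether cleavage is selective for secondary (isopropyl) aryl ethers over methyl ethers at low temperature and should release the A-C2 and B-C6 hydroxyls.

Compound list
1 | 3,5-dimethylanisole | COc1cc(C)cc(C)c1 | starting material
2 | 2-methoxy-4,6-dimethylphenyllithium (formed in the flask) | [Li]c1c(C)cc(C)cc1OC | intermediate
3 | methyl 2-methoxy-4,6-dimethylbenzoate | COC(=O)c1c(C)cc(C)cc1OC | intermediate
4 | N-methoxy-N-methylacetamide | CC(=O)N(C)OC | starting material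
5 | [3-methoxy-2-(methoxycarbonyl)-5-methylphenyl]methyllithium (formed in the flask) | [Li]Cc1cc(C)cc(OC)c1C(=O)OC | intermediate
6 | methyl 2-methoxy-4-methyl-6-(2-oxopropyl)benzoate | COC(=O)c1c(CC(C)=O)cc(C)cc1OC | intermediate
7 | 8-methoxy-6-methylnaphthalene-1,3-diol | COc1cc(C)cc2cc(O)cc(O)c12 | intermediate
8 | 8-methoxy-6-methyl-3-(propan-2-yloxy)naphthalen-1-ol | COc1cc(C)cc2cc(OC(C)C)cc(O)c12 | intermediate
9 | 1,8-dimethoxy-6-methyl-3-(propan-2-yloxy)naphthalene | COc1cc(C)cc2cc(OC(C)C)cc(OC)c12 | intermediate
10 | N-{[4,5-dimethoxy-7-methyl-2-(propan-2-yloxy)naphthalen-1-yl]methylidene}-N-methylmethanaminium chloride (formed in the flask) | COc1cc(C)cc2c(C=[N+](C)C)c(OC(C)C)cc(OC)c12.[Cl-] | intermediate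
11 | 4,5-dimethoxy-7-methyl-2-(propan-2-yloxy)naphthalene-1-carbaldehyde | COc1cc(C)cc2c(C=O)c(OC(C)C)cc(OC)c12 | intermediate
12 | 2,3-dihydroxybenzaldehyde | O=Cc1cccc(O)c1O | starting material
13 | 2-hydroxy-3-(propan-2-yloxy)benzaldehyde | CC(C)Oc1cccc(C=O)c1O | intermediate
14 | 2-methoxy-3-(propan-2-yloxy)benzaldehyde | COc1c(C=O)cccc1OC(C)C | intermediate
15 | 1-[2-methoxy-3-(propan-2-yloxy)phenyl]propan-1-ol (racemic) | CCC(O)c1cccc(OC(C)C)c1OC | intermediate
16 | 1-[2-methoxy-3-(propan-2-yloxy)phenyl]propan-1-one | CCC(=O)c1cccc(OC(C)C)c1OC | intermediate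
17 | lithium 1-[4,5-dimethoxy-7-methyl-2-(propan-2-yloxy)naphthalen-1-yl]-3-[2-methoxy-3-(propan-2-yloxy)phenyl]-2-methyl-3-oxopropan-1-olate (diastereomer mixture, racemic; formed in the flask) | [Li]OC(c1c(OC(C)C)cc(OC)c2c(OC)cc(C)cc12)C(C)C(=O)c1cccc(OC(C)C)c1OC | intermediate
18 | 1-[4,5-dimethoxy-7-methyl-2-(propan-2-yloxy)naphthalen-1-yl]-3-[2-methoxy-3-(propan-2-yloxy)phenyl]-2-methyl-3-oxopropyl methanesulfonate (diastereomer mixture, racemic; formed in the flask) | CS(=O)(=O)OC(c1c(OC(C)C)cc(OC)c2c(OC)cc(C)cc12)C(C)C(=O)c1cccc(OC(C)C)c1OC | intermediate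
19 | (E)-3-[4,5-dimethoxy-7-methyl-2-(propan-2-yloxy)naphthalen-1-yl]-1-[2-methoxy-3-(propan-2-yloxy)phenyl]-2-methylprop-2-en-1-one | C/C(=C\c1c(OC(C)C)cc(OC)c2c(OC)cc(C)cc12)C(=O)c1cccc(OC(C)C)c1OC | intermediate
20 | 3-[4,5-dimethoxy-7-methyl-2-(propan-2-yloxy)naphthalen-1-yl]-7-methoxy-2-methyl-6-(propan-2-yloxy)-2,3-dihydro-1H-inden-1-one (racemic, cis/trans mixture) | CC1C(=O)c2c(OC)c(OC(C)C)ccc2C1c1c(OC(C)C)cc(OC)c2c(OC)cc(C)cc12 | intermediate
21 | tert-butyl({1-[4,5-dimethoxy-7-methyl-2-(propan-2-yloxy)naphthalen-1-yl]-4-methoxy-2-methyl-5-(propan-2-yloxy)-1H-inden-3-yl}oxy)dimethylsilane (racemic) | CC1=C(O[Si](C)(C)C(C)(C)C)c2c(OC)c(OC(C)C)ccc2C1c1c(OC(C)C)cc(OC)c2c(OC)cc(C)cc12 | intermediate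
22 | bromoform | BrC(Br)Br | starting material
23 | dibromocarbene adduct of 21 across the enol ether bond: 1,1-dibromo-1a-methyl-6a-[tert-butyl(dimethyl)silyloxy]-1,1a,6,6a-tetrahydrocyclopropa[a]indene carrying the 5-methoxy, 4-isopropoxy and 6-naphthyl groups of 21 (racemic; formed in the flask) | CC12C(c3c(OC(C)C)cc(OC)c4c(OC)cc(C)cc34)c3ccc(OC(C)C)c(OC)c3C1(O[Si](C)(C)C(C)(C)C)C2(Br)Br | intermediate
24 | 2-bromo-4-[4,5-dimethoxy-7-methyl-2-(propan-2-yloxy)naphthalen-1-yl]-8-methoxy-3-methyl-7-(propan-2-yloxy)naphthalen-1(4H)-one (racemic; formed in the flask) | O=C1C(Br)=C(C)C(c2c(OC(C)C)cc(OC)c3c(OC)cc(C)cc23)c2ccc(OC(C)C)c(OC)c12 | intermediate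
25 | 2-bromo-4-[4,5-dimethoxy-7-methyl-2-(propan-2-yloxy)naphthalen-1-yl]-8-methoxy-3-methyl-7-(propan-2-yloxy)naphthalen-1-ol | Cc1c(Br)c(O)c2c(OC)c(OC(C)C)ccc2c1-c1c(OC(C)C)cc(OC)c2c(OC)cc(C)cc12 | intermediate
26 | 4-[4,5-dimethoxy-7-methyl-2-(propan-2-yloxy)naphthalen-1-yl]-8-methoxy-3-methyl-7-(propan-2-yloxy)naphthalen-1-ol | Cc1cc(O)c2c(OC)c(OC(C)C)ccc2c1-c1c(OC(C)C)cc(OC)c2c(OC)cc(C)cc12 | intermediate
27 | 4,5,5'-trimethoxy-2',7-dimethyl-[1,1'-binaphthalene]-2,4',6'-triol | COc1cc(C)cc2c(-c3c(C)cc(O)c4c(OC)c(O)ccc34)c(O)cc(OC)c12 | target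

Total step count: 16. Longest linear sequence: 12 (steps 1 to 6, then 11 to 16).

Steps most likely to fail

Step 12 (Nazarov cyclisation). The dialkoxynaphthyl group may stabilise the cation so strongly that electrocyclisation onto the benzoyl ring is slow, letting acid-induced loss of isopropyl groups or of the naphthyl unit take over. The fallback builds the five-membered ring before the naphthyl group is attached; it sets out from ketone 16 and naphthalene 9 and returns at indanone 20. Alpha-methylenation of 16 with paraformaldehyde and i-Pr2NH·CF3CO2H in THF at reflux should give 1-[2-methoxy-3-(propan-2-yloxy)phenyl]-2-methylprop-2-en-1-one F1. Nazarov cyclisation of this simple aryl isopropenyl ketone (CH3SO3H, CH2Cl2) should give 7-methoxy-2-methyl-6-(propan-2-yloxy)-2,3-dihydro-1H-inden-1-one F2. Dehydrogenation with IBX in DMSO at 70 °C should give 7-methoxy-2-methyl-6-(propan-2-yloxy)-1H-inden-1-one F3. Conjugate Friedel–Crafts addition of naphthalene 9 through its nucleophilic A-C1 to F3, catalysed by Sc(OTf)3 in CH2Cl2 at low temperature, should then give 20.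

Step 14 (carbene ring expansion). The carbene may be captured by the alkoxynaphthalene ring, or the base may shift the indene double bond or cleave the enol ether before cyclopropanation. The fallback keeps the one-carbon insertion but uses a non-basic carbenoid and an oxidative ring opening; it sets out from silyl enol ether 21 and returns at naphthol 26, so step 15 is skipped. Simmons–Smith cyclopropanation (Et2Zn, CH2I2, CH2Cl2, 0 °C) should give the siloxycyclopropane F4. FeCl3 in DMF at 0 °C should open the ring-fusion bond to the ring-expanded 3-chloro-3-methyl-3,4-dihydronaphthalen-1(2H)-one F5. NaOAc in MeOH at reflux should eliminate HCl to the 4H-naphthalen-1-one F6, which enolises to 26.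

Step 4 (regioselective mono-etherification). Exchange with a secondary alcohol may be slow or unselective, and the diol may self-condense under acid. The fallback differentiates the two hydroxyls by steric bulk; it sets out from diol 7 and returns at naphthalene 9. Silylation with i-Pr3SiCl and imidazole in DMF at 0 °C should occur at the unhindered 3-hydroxyl to give 8-methoxy-6-methyl-3-[tri(propan-2-yl)silyloxy]naphthalen-1-ol F7. Methylation (NaH, MeI, THF, 0 °C) should give [(4,5-dimethoxy-7-methylnaphthalen-2-yl)oxy]tri(propan-2-yl)silane F8. Bu4NF in THF should give 4,5-dimethoxy-7-methylnaphthalen-2-ol F9, and Williamson alkylation with 2-bromopropane and K2CO3 in DMF should give 9.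

Further compounds
F1 | step 12 | 1-[2-methoxy-3-(propan-2-yloxy)phenyl]-2-methylprop-2-en-1-one | C=C(C)C(=O)c1cccc(OC(C)C)c1OC
F2 | step 12 | 7-methoxy-2-methyl-6-(propan-2-yloxy)-2,3-dihydro-1H-inden-1-one (racemic) | CC1Cc2ccc(OC(C)C)c(OC)c2C1=O
F3 | step 12 | 7-methoxy-2-methyl-6-(propan-2-yloxy)-1H-inden-1-one | CC1=Cc2ccc(OC(C)C)c(OC)c2C1=O
F4 | step 14 | methylene adduct of 21 across the enol ether bond: 1a-methyl-6a-[tert-butyl(dimethyl)silyloxy]-1,1a,6,6a-tetrahydrocyclopropa[a]indene carrying the 5-methoxy, 4-isopropoxy and 6-naphthyl groups of 21 (racemic) | CC12CC1(O[Si](C)(C)C(C)(C)C)c1c(OC)c(OC(C)C)ccc1C2c1c(OC(C)C)cc(OC)c2c(OC)cc(C)cc12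
F5 | step 14 | 3-chloro-4-[4,5-dimethoxy-7-methyl-2-(propan-2-yloxy)naphthalen-1-yl]-8-methoxy-3-methyl-7-(propan-2-yloxy)-3,4-dihydronaphthalen-1(2H)-one (racemic) | O=C1CC(C)(Cl)C(c2c(OC(C)C)cc(OC)c3c(OC)cc(C)cc23)c2ccc(OC(C)C)c(OC)c12
F6 | step 14 | 4-[4,5-dimethoxy-7-methyl-2-(propan-2-yloxy)naphthalen-1-yl]-8-methoxy-3-methyl-7-(propan-2-yloxy)naphthalen-1(4H)-one (racemic) | O=C1C=C(C)C(c2c(OC(C)C)cc(OC)c3c(OC)cc(C)cc23)c2ccc(OC(C)C)c(OC)c12
F7 | step 4 | 8-methoxy-6-methyl-3-[tri(propan-2-yl)silyloxy]naphthalen-1-ol | COc1cc(C)cc2cc(O[Si](C(C)C)(C(C)C)C(C)C)cc(O)c12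
F8 | step 4 | [(4,5-dimethoxy-7-methylnaphthalen-2-yl)oxy]tri(propan-2-yl)silane | COc1cc(C)cc2cc(O[Si](C(C)C)(C(C)C)C(C)C)cc(OC)c12
F9 | step 4 | 4,5-dimethoxy-7-methylnaphthalen-2-ol | COc1cc(C)cc2cc(O)cc(OC)c12
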